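## Retrosynthetic overview

1. The ring ketone comes from a last-step alcohol oxidation. The appended α-methyl-γ-butyrolactone is joined late by an intermolecular vinylogous Mannich reaction between 3-methyl-2-silyloxyfuran and the N-acyliminium ion of the complete macrocyclic core, then hydrogenation.
2. The eleven-membered aza-ring comes from ring-closing metathesis of an N-allyl lactam and a homoallylic silyl ether (made by allylboration of an aldehyde).
3. The 3-silyloxypyrrolidinone and the cis-fused lactone arise together in a lactone-to-lactam switch: allylamine condenses with a γ-lactone aldehyde, nitrogen acylates on the old lactone, and the freed alcohol re-lactonises on an acetic acid arm. The lactone methyl follows by enolate methylation.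
4. The trisubstituted γ-lactone comes from a butenolide by malonate Michael addition, α-allylation and α-hydroxylation, each anti to the neighbouring ring substituent.
5. The butenolide comes from an Evans syn-aldol (butanoyl imide + acrolein), reduction and acrylate ring-closing metathesis. Ring order: butenolide → pyrrolidinone + fused lactone (one step) → macrocycle → appended lactone.

Assumption: centres that are erased later (the methoxy-bearing N,O-acetal carbon from step 13, the carbinol from step 17) and the ring-alkene geometry from step 19 are carried as mixtures, so their SMILES leave them undefined.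

## Route

Step 1
Reactants: 1 (S)-4-benzyl-1,3-oxazolidin-2-one; 2 butanoyl chloride
Product: 4 (S)-4-benzyl-3-butanoyl-1,3-oxazolidin-2-one, via lithium oxazolidinide 3 (not isolated)
Conditions: nBuLi, THF, −78 °C; then 2, −78 → 0 °C
Reagents that add atoms: butanoyl chloride CCCC(=O)Cl
Why: N-acylation of the lithiated auxiliary by an acid chloride is clean and forms no stereocentre.

Step 2
Reactants: 4 (S)-4-benzyl-3-butanoyl-1,3-oxazolidin-2-one; 5 acrolein
Product: 8 (S)-4-benzyl-3-[(2S,3R)-2-ethyl-3-hydroxypent-4-enoyl]-1,3-oxazolidin-2-one, via Z-dibutylboron enolate 6 (not isolated), via boron aldolate 7 (not isolated)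
Conditions: Bu2BOTf, Et3N, CH2Cl2, 0 °C; acrolein, −78 → 0 °C; then pH 7 buffer, MeOH, H2O2, 0 °C
Reagents that add atoms: acrolein C=CC=O
Why: Evans syn-aldol reaction, in which the Z-boron enolate reacts through a closed chair transition state on the enolate face opposite the benzyl group, setting the ethyl-bearing carbon (S) and the carbinol (R) together.

Step 3
Reactants: 8 (S)-4-benzyl-3-[(2S,3R)-2-ethyl-3-hydroxypent-4-enoyl]-1,3-oxazolidin-2-one
Product: 9 (2R,3R)-2-ethylpent-4-ene-1,3-diol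
Conditions: LiBH4, MeOH (2 equiv), THF, 0 °C
Reagents that add atoms: none
Why: Reductive cleavage of the imide at the exocyclic carbonyl releases the primary alcohol and the auxiliary without touching either stereocentre (the descriptor at the ethyl carbon changes only through priorities).

Step 4
Reactants: 9 (2R,3R)-2-ethylpent-4-ene-1,3-diol
Product: 10 (3R,4R)-4-[(tert-butyldiphenylsilyloxy)methyl]hex-1-en-3-ol
Conditions: tBuPh2SiCl, imidazole, CH2Cl2, 0 °C
Reagents that add atoms: tert-butyl(chloro)diphenylsilane CC(C)(C)[Si](Cl)(c1ccccc1)c1ccccc1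
Why: Selective silylation, since the bulky silyl chloride reacts at the primary hydroxyl much faster than at the branched secondary allylic one.

Step 5
Reactants: 10 (3R,4R)-4-[(tert-butyldiphenylsilyloxy)methyl]hex-1-en-3-ol; 11 acryloyl chloride
Product: 12 (3R,4R)-4-[(tert-butyldiphenylsilyloxy)methyl]hex-1-en-3-yl prop-2-enoate
Conditions: acryloyl chloride, Et3N, 4-(dimethylamino)pyridine (cat.), CH2Cl2, −20 → 0 °C
Reagents that add atoms: acryloyl chloride C=CC(=O)Cl
Why: Simple O-acylation of the secondary allylic alcohol, with retention at the carbinol.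

Step 6
Reactants: 12 (3R,4R)-4-[(tert-butyldiphenylsilyloxy)methyl]hex-1-en-3-yl prop-2-enoate
Product: 13 (5R)-5-[(2R)-1-(tert-butyldiphenylsilyloxy)butan-2-yl]furan-2(5H)-one
Conditions: second-generation Grubbs catalyst RuCl2(=CHPh)(H2IMes)(PCy3) (5 mol %), CH2Cl2 (5 mM), 40 °C
Reagents that add atoms: none
Why: Ring-closing metathesis of an allyl acrylate to a butenolide is a favourable five-membered closure driven by loss of ethene, and no stereocentre is affected.

Step 7
Reactants: 13 (5R)-5-[(2R)-1-(tert-butyldiphenylsilyloxy)butan-2-yl]furan-2(5H)-one; 14 dibenzyl malonate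
Product: 15 dibenzyl 2-[(2R,3S)-2-[(2R)-1-(tert-butyldiphenylsilyloxy)butan-2-yl]-5-oxooxolan-3-yl]propanedioate
Conditions: NaH (0.2 equiv), THF, 0 → 23 °C
Reagents that add atoms: dibenzyl malonate O=C(CC(=O)OCc1ccccc1)OCc1ccccc1
Why: Intermolecular Michael addition of the soft malonate anion to the butenolide occurs anti to the bulky 5-substituent, giving the trans lactone and setting the ring carbon that carries the future lactone arm.

Step 8
Reactants: 15 dibenzyl 2-[(2R,3S)-2-[(2R)-1-(tert-butyldiphenylsilyloxy)butan-2-yl]-5-oxooxolan-3-yl]propanedioate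
Product: 17 2-[(2R,3R)-2-[(2R)-1-(tert-butyldiphenylsilyloxy)butan-2-yl]-5-oxooxolan-3-yl]acetic acid, via malonic acid 16 (not isolated)
Conditions: H2 (1 atm), 10% Pd/C, EtOAc, 23 °C; filter; toluene, 110 °C
Reagents that add atoms: none
Why: Neutral hydrogenolysis of the benzyl esters followed by thermal decarboxylation of the malonic acid leaves a free acetic acid arm, whose carboxylate in later steps shields its own α-position from enolisation.

Step 9
Reactants: 17 2-[(2R,3R)-2-[(2R)-1-(tert-butyldiphenylsilyloxy)butan-2-yl]-5-oxooxolan-3-yl]acetic acid; 18 allyl bromide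
Product: 20 2-[(2R,3R,4R)-2-[(2R)-1-(tert-butyldiphenylsilyloxy)butan-2-yl]-5-oxo-4-(prop-2-en-1-yl)oxolan-3-yl]acetic acid, via dilithium carboxylate enolate 19 (not isolated)
Conditions: LiN(SiMe3)2 (2.2 equiv), THF, −78 °C; allyl bromide, −78 → −30 °C; 1 M HCl
Reagents that add atoms: allyl bromide C=CCBr
Why: Lactone enolate alkylation, in which the amide base deprotonates only the acid O–H and the lactone α-CH2 and the allyl group enters anti to the adjacent ring substituent (this centre is re-set in step 10).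

Step 10
Reactants: 20 2-[(2R,3R,4R)-2-[(2R)-1-(tert-butyldiphenylsilyloxy)butan-2-yl]-5-oxo-4-(prop-2-en-1-yl)oxolan-3-yl]acetic acid
Product: 22 2-[(2S,3S,4R)-2-[(2R)-1-(tert-butyldiphenylsilyloxy)butan-2-yl]-4-hydroxy-5-oxo-4-(prop-2-en-1-yl)oxolan-3-yl]acetic acid, via dipotassium carboxylate enolate 21 (not isolated)
Conditions: KN(SiMe3)2 (2.3 equiv), THF, −78 °C; 2-(phenylsulfonyl)-3-phenyloxaziridine, −78 °C; 1 M HCl
Reagents that add atoms: 2-(benzenesulfonyl)-3-phenyloxaziridine O=S(=O)(c1ccccc1)N1OC1c1ccccc1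
Why: Davis enolate hydroxylation, in which oxygen is delivered to the tetrasubstituted lactone enolate anti to the adjacent acetic acid arm, so the hydroxyl ends trans and the allyl group cis to that arm (the quaternary carbinol of the target, R).

Step 11
Reactants: 22 2-[(2S,3S,4R)-2-[(2R)-1-(tert-butyldiphenylsilyloxy)butan-2-yl]-4-hydroxy-5-oxo-4-(prop-2-en-1-yl)oxolan-3-yl]acetic acid
Product: 24 2-[(2S,3S,4R)-2-[(2R)-1-(tert-butyldiphenylsilyloxy)butan-2-yl]-4-(tert-butyldimethylsilyloxy)-5-oxo-4-(prop-2-en-1-yl)oxolan-3-yl]acetic acid, via bis-silylated ether ester 23 (not isolated)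
Conditions: tBuMe2SiOSO2CF3 (3 equiv), 2,6-lutidine, CH2Cl2, 0 → 23 °C; then AcOH, THF, H2O
Reagents that add atoms: tert-butyldimethylsilyl trifluoromethanesulfonate CC(C)(C)[Si](C)(C)OS(=O)(=O)C(F)(F)F
Why: The silyl triflate silylates the hindered tertiary alcohol (and transiently the acid, whose silyl ester hydrolyses on work-up), which later prevents the tertiary oxygen from competing for the lactone carbonyl.

Step 12
Reactants: 24 2-[(2S,3S,4R)-2-[(2R)-1-(tert-butyldiphenylsilyloxy)butan-2-yl]-4-(tert-butyldimethylsilyloxy)-5-oxo-4-(prop-2-en-1-yl)oxolan-3-yl]acetic acid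
Product: 26 2-[(2S,3S,4R)-2-[(2R)-1-(tert-butyldiphenylsilyloxy)butan-2-yl]-4-(tert-butyldimethylsilyloxy)-5-oxo-4-(2-oxoethyl)oxolan-3-yl]acetic acid, via secondary ozonide 25 (not isolated)
Conditions: O3, CH2Cl2, −78 °C; then PPh3, −78 → 23 °C
Reagents that add atoms: ozone [O-][O+]=O
Why: Ozonolysis with reductive work-up cleaves the only alkene to the aldehyde and leaves all stereocentres untouched.

Step 13
Reactants: 26 2-[(2S,3S,4R)-2-[(2R)-1-(tert-butyldiphenylsilyloxy)butan-2-yl]-4-(tert-butyldimethylsilyloxy)-5-oxo-4-(2-oxoethyl)oxolan-3-yl]acetic acid; 27 allylamine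
Product: 30 (3R)-3-[(2S,3S)-2-[(2R)-1-(tert-butyldiphenylsilyloxy)butan-2-yl]-5-oxooxolan-3-yl]-3-(tert-butyldimethylsilyloxy)-5-methoxy-1-(prop-2-en-1-yl)pyrrolidin-2-one (5-epimer mixture), via N-allyl imine 28 (not isolated), via ring-opened methoxy lactam hydroxy acid 29 (not isolated)
Conditions: allylamine (2 equiv), MeOH, 3 Å sieves, 23 → 55 °C; evaporate; camphorsulfonic acid (0.3 equiv), MeOH, 23 °C
Reagents that add atoms: allylamine C=CCN; methanol CO
Why: Imine condensation, 5-exo intramolecular aminolysis of the old lactone and acid-promoted relactonisation of the freed secondary alcohol onto the acetic acid arm (a translactonisation driven by amide formation) give the N-allyl N,O-acetal lactam and a lactone that is cis β,γ-disubstituted because its precursor was trans; no stereocentre is touched.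

Step 14
Reactants: 30 (3R)-3-[(2S,3S)-2-[(2R)-1-(tert-butyldiphenylsilyloxy)butan-2-yl]-5-oxooxolan-3-yl]-3-(tert-butyldimethylsilyloxy)-5-methoxy-1-(prop-2-en-1-yl)pyrrolidin-2-one; 31 iodomethane
Product: 33 (3R)-3-[(2S,3S,4S)-2-[(2R)-1-(tert-butyldiphenylsilyloxy)butan-2-yl]-4-methyl-5-oxooxolan-3-yl]-3-(tert-butyldimethylsilyloxy)-5-methoxy-1-(prop-2-en-1-yl)pyrrolidin-2-one, via lithium lactone enolate 32 (not isolated)
Conditions: LiN(iPr)2 (1.15 equiv), THF, −78 °C; MeI, −78 → −40 °C
Reagents that add atoms: iodomethane CI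
Why: Enolate methylation of the only enolisable carbonyl (the lactam α-carbon is quaternary), with MeI entering the face opposite both the quaternary β-substituent and the γ-substituent, giving the α,β-trans methyl lactone (S).

Step 15
Reactants: 33 (3R)-3-[(2S,3S,4S)-2-[(2R)-1-(tert-butyldiphenylsilyloxy)butan-2-yl]-4-methyl-5-oxooxolan-3-yl]-3-(tert-butyldimethylsilyloxy)-5-methoxy-1-(prop-2-en-1-yl)pyrrolidin-2-one
Product: 34 (3R)-3-(tert-butyldimethylsilyloxy)-3-[(2S,3S,4S)-2-[(2R)-1-hydroxybutan-2-yl]-4-methyl-5-oxooxolan-3-yl]-5-methoxy-1-(prop-2-en-1-yl)pyrrolidin-2-one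
Conditions: Bu4NF, AcOH, THF, 0 → 23 °C
Reagents that add atoms: none
Why: Buffered fluoride desilylation removes the unhindered primary silyl ether while the shielded tertiary silyl ether stays.

Step 16
Reactants: 34 (3R)-3-(tert-butyldimethylsilyloxy)-3-[(2S,3S,4S)-2-[(2R)-1-hydroxybutan-2-yl]-4-methyl-5-oxooxolan-3-yl]-5-methoxy-1-(prop-2-en-1-yl)pyrrolidin-2-one
Product: 35 (2S)-2-[(2R,3S,4S)-3-[(3R)-3-(tert-butyldimethylsilyloxy)-5-methoxy-2-oxo-1-(prop-2-en-1-yl)pyrrolidin-3-yl]-4-methyl-5-oxooxolan-2-yl]butanal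
Conditions: Dess–Martin periodinane, CH2Cl2, 0 → 23 °C
Reagents that add atoms: none
Why: Dess–Martin oxidation is non-basic, so the α-stereocentre and the β-acyloxy group of the aldehyde survive; the crude aldehyde is used at once.

Step 17
Reactants: 35 (2S)-2-[(2R,3S,4S)-3-[(3R)-3-(tert-butyldimethylsilyloxy)-5-methoxy-2-oxo-1-(prop-2-en-1-yl)pyrrolidin-3-yl]-4-methyl-5-oxooxolan-2-yl]butanal; 36 allylboronic acid pinacol ester
Product: 38 homoallylic alcohol (35 with CHO converted to CH(OH)CH2CH=CH2; carbinol epimer mixture), via pinacol borate 37 (not isolated)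
Conditions: 36 (1.5 equiv), CH2Cl2, 23 °C; aqueous NaHCO3 work-up
Reagents that add atoms: allylboronic acid pinacol ester C=CCB1OC(C)(C)C(C)(C)O1
Why: Uncatalysed allylboration (carbonyl allylation through a six-membered transition state) is neutral and aldehyde-selective; the new carbinol is not controlled because it is oxidised in step 24.

Step 18
Reactants: 38 homoallylic alcohol
Product: 39 homoallylic tert-butyldimethylsilyl ether of 38
Conditions: tBuMe2SiCl, imidazole, DMF, 23 → 40 °C
Reagents that add atoms: tert-butyl(chloro)dimethylsilane CC(C)(C)[Si](C)(C)Cl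
Why: Standard silylation under conditions that do not ionise the N,O-acetal, so that no free hydroxyl is present in step 21.

Step 19
Reactants: 39 homoallylic silyl ether diene
Product: 40 macrocyclic alkene N,O-acetal (eleven-membered ring closed between the two allyl termini; E/Z mixture)
Conditions: second-generation Grubbs catalyst RuCl2(=CHPh)(H2IMes)(PCy3) (10 mol %), CH2Cl2 (1 mM), 40 °C
Reagents that add atoms: none
Why: Ring-closing metathesis of two unhindered terminal alkenes, helped by the cis arrangement of the two chain-bearing substituents on the fused lactone, which holds the termini close; no stereocentre changes.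

Step 20
Reactants: 41 3-methylfuran-2(5H)-one
Product: 42 triisopropyl[(3-methylfuran-2-yl)oxy]silane
Conditions: iPr3SiOSO2CF3, Et3N, CH2Cl2, 0 °C
Reagents that add atoms: triisopropylsilyl trifluoromethanesulfonate CC(C)[Si](C(C)C)(C(C)C)OS(=O)(=O)C(F)(F)F
Why: Soft enolisation and O-silylation of the butenolide give the aromatic 2-silyloxyfuran, a stable dienolate equivalent.

Step 21
Reactants: 40 macrocyclic alkene N,O-acetal; 42 triisopropyl[(3-methylfuran-2-yl)oxy]silane
Product: 44 vinylogous Mannich adduct (40 with OMe replaced by the (2S)-4-methyl-5-oxo-2,5-dihydrofuran-2-yl group; new aminal-derived carbon S), via N-acyliminium triflate 43 (not isolated)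
Conditions: iPr3SiOSO2CF3 (0.2 equiv), 42 (2 equiv), CH2Cl2, −78 → −40 °C
Reagents that add atoms: triisopropyl[(3-methylfuran-2-yl)oxy]silane Cc1ccoc1O[Si](C(C)C)(C(C)C)C(C)C
Why: Intermolecular vinylogous Mannich reaction in which the furan 5-position attacks the bridged N-acyliminium ion from the face away from the ansa chain (syn to the silyloxy group), with the threo relationship that silyloxyfurans normally favour with five-membered N-acyliminium ions.

Step 22
Reactants: 44 vinylogous Mannich adduct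
Product: 45 saturated bis-silyl ether (ring alkene and butenolide alkene reduced; new methyl-bearing carbon S)
Conditions: H2 (1 atm), 5% Rh/Al2O3, EtOAc, 23 °C
Reagents that add atoms: none
Why: Heterogeneous hydrogenation reduces both alkenes, adding hydrogen to the butenolide face opposite its γ-substituent to give the cis α-methyl-γ-substituted lactone.

Step 23
Reactants: 45 saturated bis-silyl ether
Product: 46 diol (tertiary lactam carbinol and secondary ring carbinol free)
Conditions: HF·pyridine, pyridine, THF, 0 → 23 °C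
Reagents that add atoms: none
Why: Acidic fluoride desilylation frees both alcohols without generating an alkoxide, so the lactone cannot migrate to the tertiary oxygen.

Step 24
Reactants: 46 diol
Product: 47 target CNP0221273.1 (stereocentres in SMILES order S, R, S, S, S, S, R, S)
Conditions: Dess–Martin periodinane, CH2Cl2, 23 °C
Reagents that add atoms: none
Why: Dess–Martin oxidation converts the secondary alcohol to the ketone under non-basic conditions (no β-elimination of the lactone oxygen, no epimerisation of the ethyl centre), and the tertiary alcohol is inert.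

## Compound list

1 | (S)-4-benzyl-1,3-oxazolidin-2-one | O=C1N[C@@H](Cc2ccccc2)CO1 | starting material
2 | butanoyl chloride | CCCC(=O)Cl | starting material
3 | lithium (S)-4-benzyl-2-oxo-1,3-oxazolidin-3-ide | [Li]N1[C@@H](Cc2ccccc2)COC1=O | intermediate (not isolated)
4 | (S)-4-benzyl-3-butanoyl-1,3-oxazolidin-2-one | CCCC(=O)N1[C@@H](Cc2ccccc2)COC1=O | intermediate
5 | acrolein | C=CC=O | starting material
6 | Z-dibutylboron enolate of 4 | CC/C=C(\OB(CCCC)CCCC)N1[C@@H](Cc2ccccc2)COC1=O | intermediate (not isolated)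
7 | dibutylboron aldolate of 8 | CC[C@@H]([C@H](OB(CCCC)CCCC)C=C)C(=O)N1[C@@H](Cc2ccccc2)COC1=O | intermediate (not isolated)
8 | (S)-4-benzyl-3-[(2S,3R)-2-ethyl-3-hydroxypent-4-enoyl]-1,3-oxazolidin-2-one | CC[C@@H]([C@H](O)C=C)C(=O)N1[C@@H](Cc2ccccc2)COC1=O | intermediate
9 | (2R,3R)-2-ethylpent-4-ene-1,3-diol | CC[C@@H]([C@H](O)C=C)CO | intermediate
10 | (3R,4R)-4-[(tert-butyldiphenylsilyloxy)methyl]hex-1-en-3-ol | CC[C@@H]([C@H](O)C=C)CO[Si](c1ccccc1)(c1ccccc1)C(C)(C)C | intermediate
11 | acryloyl chloride | C=CC(=O)Cl | starting material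
12 | (3R,4R)-4-[(tert-butyldiphenylsilyloxy)methyl]hex-1-en-3-yl prop-2-enoate | CC[C@@H]([C@H](OC(=O)C=C)C=C)CO[Si](c1ccccc1)(c1ccccc1)C(C)(C)C | intermediate
13 | (5R)-5-[(2R)-1-(tert-butyldiphenylsilyloxy)butan-2-yl]furan-2(5H)-one | CC[C@@H]([C@@H]1OC(=O)C=C1)CO[Si](c2ccccc2)(c2ccccc2)C(C)(C)C | intermediate
14 | dibenzyl malonate | O=C(CC(=O)OCc1ccccc1)OCc1ccccc1 | starting material
15 | dibenzyl 2-[(2R,3S)-2-[(2R)-1-(tert-butyldiphenylsilyloxy)butan-2-yl]-5-oxooxolan-3-yl]propanedioate | CC[C@@H]([C@@H]1OC(=O)C[C@H]1C(C(=O)OCc2ccccc2)C(=O)OCc2ccccc2)CO[Si](c3ccccc3)(c3ccccc3)C(C)(C)C | intermediate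
16 | malonic acid from 15 | CC[C@@H]([C@@H]1OC(=O)C[C@H]1C(C(=O)O)C(=O)O)CO[Si](c2ccccc2)(c2ccccc2)C(C)(C)C | intermediate (not isolated)
17 | 2-[(2R,3R)-2-[(2R)-1-(tert-butyldiphenylsilyloxy)butan-2-yl]-5-oxooxolan-3-yl]acetic acid | CC[C@@H]([C@@H]1OC(=O)C[C@H]1CC(=O)O)CO[Si](c2ccccc2)(c2ccccc2)C(C)(C)C | intermediate
18 | allyl bromide | C=CCBr | starting material
19 | dilithium carboxylate lactone enolate of 17 | CC[C@@H]([C@@H]1OC(O[Li])=C[C@H]1CC(=O)O[Li])CO[Si](c2ccccc2)(c2ccccc2)C(C)(C)C | intermediate (not isolated)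
20 | 2-[(2R,3R,4R)-2-[(2R)-1-(tert-butyldiphenylsilyloxy)butan-2-yl]-5-oxo-4-(prop-2-en-1-yl)oxolan-3-yl]acetic acid | CC[C@@H]([C@@H]1OC(=O)[C@H](CC=C)[C@H]1CC(=O)O)CO[Si](c2ccccc2)(c2ccccc2)C(C)(C)C | intermediate
21 | dipotassium carboxylate lactone enolate of 20 | CC[C@@H]([C@@H]1OC(O[K])=C(CC=C)[C@H]1CC(=O)O[K])CO[Si](c2ccccc2)(c2ccccc2)C(C)(C)C | intermediate (not isolated)
22 | 2-[(2S,3S,4R)-2-[(2R)-1-(tert-butyldiphenylsilyloxy)butan-2-yl]-4-hydroxy-5-oxo-4-(prop-2-en-1-yl)oxolan-3-yl]acetic acid | CC[C@@H]([C@@H]1OC(=O)[C@@](O)(CC=C)[C@H]1CC(=O)O)CO[Si](c2ccccc2)(c2ccccc2)C(C)(C)C | intermediate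
23 | tert-butyldimethylsilyl ether and silyl ester of 22 | CC[C@@H]([C@@H]1OC(=O)[C@@](O[Si](C)(C)C(C)(C)C)(CC=C)[C@H]1CC(=O)O[Si](C)(C)C(C)(C)C)CO[Si](c2ccccc2)(c2ccccc2)C(C)(C)C | intermediate (not isolated)
24 | 2-[(2S,3S,4R)-2-[(2R)-1-(tert-butyldiphenylsilyloxy)butan-2-yl]-4-(tert-butyldimethylsilyloxy)-5-oxo-4-(prop-2-en-1-yl)oxolan-3-yl]acetic acid | CC[C@@H]([C@@H]1OC(=O)[C@@](O[Si](C)(C)C(C)(C)C)(CC=C)[C@H]1CC(=O)O)CO[Si](c2ccccc2)(c2ccccc2)C(C)(C)C | intermediate
25 | secondary ozonide (1,2,4-trioxolane) of 24 | CC[C@@H]([C@@H]1OC(=O)[C@@](O[Si](C)(C)C(C)(C)C)(CC2OCOO2)[C@H]1CC(=O)O)CO[Si](c3ccccc3)(c3ccccc3)C(C)(C)C | intermediate (not isolated)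
26 | 2-[(2S,3S,4R)-2-[(2R)-1-(tert-butyldiphenylsilyloxy)butan-2-yl]-4-(tert-butyldimethylsilyloxy)-5-oxo-4-(2-oxoethyl)oxolan-3-yl]acetic acid | CC[C@@H]([C@@H]1OC(=O)[C@@](O[Si](C)(C)C(C)(C)C)(CC=O)[C@H]1CC(=O)O)CO[Si](c2ccccc2)(c2ccccc2)C(C)(C)C | intermediate
27 | allylamine | C=CCN | starting material
28 | N-allyl imine of 26 | CC[C@@H]([C@@H]1OC(=O)[C@@](O[Si](C)(C)C(C)(C)C)(CC=NCC=C)[C@H]1CC(=O)O)CO[Si](c2ccccc2)(c2ccccc2)C(C)(C)C | intermediate (not isolated)
29 | ring-opened N-allyl 5-methoxy lactam hydroxy acid | CC[C@@H]([C@H](O)[C@H](CC(=O)O)[C@]1(O[Si](C)(C)C(C)(C)C)CC(OC)N(CC=C)C1=O)CO[Si](c2ccccc2)(c2ccccc2)C(C)(C)C | intermediate (not isolated)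
30 | (3R)-3-[(2S,3S)-2-[(2R)-1-(tert-butyldiphenylsilyloxy)butan-2-yl]-5-oxooxolan-3-yl]-3-(tert-butyldimethylsilyloxy)-5-methoxy-1-(prop-2-en-1-yl)pyrrolidin-2-one (5-epimers) | CC[C@@H]([C@@H]1OC(=O)C[C@@H]1[C@]2(O[Si](C)(C)C(C)(C)C)CC(OC)N(CC=C)C2=O)CO[Si](c3ccccc3)(c3ccccc3)C(C)(C)C | intermediate
31 | iodomethane | CI | starting material
32 | lithium lactone enolate of 30 | CC[C@@H]([C@@H]1OC(O[Li])=C[C@@H]1[C@]2(O[Si](C)(C)C(C)(C)C)CC(OC)N(CC=C)C2=O)CO[Si](c3ccccc3)(c3ccccc3)C(C)(C)C | intermediate (not isolated)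
33 | (3R)-3-[(2S,3S,4S)-2-[(2R)-1-(tert-butyldiphenylsilyloxy)butan-2-yl]-4-methyl-5-oxooxolan-3-yl]-3-(tert-butyldimethylsilyloxy)-5-methoxy-1-(prop-2-en-1-yl)pyrrolidin-2-one | CC[C@@H]([C@@H]1OC(=O)[C@@H](C)[C@@H]1[C@]2(O[Si](C)(C)C(C)(C)C)CC(OC)N(CC=C)C2=O)CO[Si](c3ccccc3)(c3ccccc3)C(C)(C)C | intermediate
34 | primary alcohol: (3R)-3-(tert-butyldimethylsilyloxy)-3-[(2S,3S,4S)-2-[(2R)-1-hydroxybutan-2-yl]-4-methyl-5-oxooxolan-3-yl]-5-methoxy-1-(prop-2-en-1-yl)pyrrolidin-2-one | CC[C@@H]([C@@H]1OC(=O)[C@@H](C)[C@@H]1[C@]2(O[Si](C)(C)C(C)(C)C)CC(OC)N(CC=C)C2=O)CO | intermediate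
35 | aldehyde: (2S)-2-[(2R,3S,4S)-3-[(3R)-3-(tert-butyldimethylsilyloxy)-5-methoxy-2-oxo-1-(prop-2-en-1-yl)pyrrolidin-3-yl]-4-methyl-5-oxooxolan-2-yl]butanal | CC[C@@H]([C@@H]1OC(=O)[C@@H](C)[C@@H]1[C@]2(O[Si](C)(C)C(C)(C)C)CC(OC)N(CC=C)C2=O)C=O | intermediate
36 | allylboronic acid pinacol ester | C=CCB1OC(C)(C)C(C)(C)O1 | starting material
37 | pinacol borate of 38 | CC[C@@H]([C@@H]1OC(=O)[C@@H](C)[C@@H]1[C@]2(O[Si](C)(C)C(C)(C)C)CC(OC)N(CC=C)C2=O)C(CC=C)OB3OC(C)(C)C(C)(C)O3 | intermediate (not isolated)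
38 | homoallylic alcohol (carbinol epimers) | CC[C@@H]([C@@H]1OC(=O)[C@@H](C)[C@@H]1[C@]2(O[Si](C)(C)C(C)(C)C)CC(OC)N(CC=C)C2=O)C(O)CC=C | intermediate
39 | homoallylic tert-butyldimethylsilyl ether diene | CC[C@@H]([C@@H]1OC(=O)[C@@H](C)[C@@H]1[C@]2(O[Si](C)(C)C(C)(C)C)CC(OC)N(CC=C)C2=O)C(O[Si](C)(C)C(C)(C)C)CC=C | intermediate
40 | macrocyclic alkene N,O-acetal (eleven-membered ring; bis-silyl ether; E/Z and epimer mixture) | CC[C@@H]1C(O[Si](C)(C)C(C)(C)C)CC=CCN2C(=O)[C@@](O[Si](C)(C)C(C)(C)C)(CC2OC)[C@@H]2[C@H]1OC(=O)[C@H]2C | intermediate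
41 | 3-methylfuran-2(5H)-one | CC1=CCOC1=O | starting material
42 | triisopropyl[(3-methylfuran-2-yl)oxy]silane | Cc1ccoc1O[Si](C(C)C)(C(C)C)C(C)C | intermediate
43 | macrocyclic N-acyliminium trifluoromethanesulfonate | CC[C@@H]1C(O[Si](C)(C)C(C)(C)C)CC=CC[N+]2=CC[C@](O[Si](C)(C)C(C)(C)C)(C2=O)[C@@H]2[C@H]1OC(=O)[C@H]2C.[O-]S(=O)(=O)C(F)(F)F | intermediate (not isolated)
44 | vinylogous Mannich adduct (butenolide on the former aminal carbon) | CC[C@@H]1C(O[Si](C)(C)C(C)(C)C)CC=CCN2C(=O)[C@@](O[Si](C)(C)C(C)(C)C)(C[C@H]2[C@@H]2C=C(C)C(=O)O2)[C@@H]2[C@H]1OC(=O)[C@H]2C | intermediate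
45 | saturated bis-silyl ether | CC[C@@H]1C(O[Si](C)(C)C(C)(C)C)CCCCN2C(=O)[C@@](O[Si](C)(C)C(C)(C)C)(C[C@H]2[C@@H]2C[C@H](C)C(=O)O2)[C@@H]2[C@H]1OC(=O)[C@H]2C | intermediate
46 | diol (ring carbinol epimers) | CC[C@@H]1C(O)CCCCN2C(=O)[C@@](O)(C[C@H]2[C@@H]2C[C@H](C)C(=O)O2)[C@@H]2[C@H]1OC(=O)[C@H]2C | intermediate
47 | CNP0221273.1 | CC[C@@H]1C(=O)CCCCN2C(=O)[C@@](O)(C[C@H]2[C@@H]2C[C@H](C)C(=O)O2)[C@@H]2[C@H]1OC(=O)[C@H]2C | target

## Step count and risks

Total steps: 24. Longest linear sequence: 23 (steps 1–19 and 21–24); step 20 is a one-step side branch.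

Three steps most likely to fail:

Step 13 (lactone-to-lactam switch). The one-flask condensation, intramolecular aminolysis of a hindered lactone and relactonisation may stall at the imine or give enamide mixtures. The fallback sets out from 26 and separates the events. The aldehyde is first masked with MeOH, HC(OMe)3 and pyridinium p-toluenesulfonate as the dimethyl acetal acid F1. The old lactone is then opened intermolecularly with the aluminium amide from AlMe3 and allylamine; on mildly acidic work-up the freed hydroxy acid closes to the N-allyl amide lactone acetal F2. Camphorsulfonic acid in MeOH then lets the amide N–H condense with the acetal, which gives 30, where the route is rejoined.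

Step 19 (eleven-membered ring closure). Medium-ring metathesis may give oligomers. The fallback sets out from 39 and reverses the order of ring closure and fragment union. The vinylogous Mannich reaction with 42 (conditions of step 21) is run on the open-chain N,O-acetal to give the open-chain butenolide adduct F3. This is a single aminal-derived epimer whose bulky substituent next to nitrogen restricts the N-allyl rotamers. Ring-closing metathesis of F3 under the step 19 conditions then gives 44, where the route is rejoined.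

Step 21 (facial and threo selectivity of the fragment union). Both new centres rely on substrate control, and the silyloxy group on the face to be attacked could erode it. The fallback sets out from 40 and changes the controlling element. Both silyl ethers are removed first with HF·pyridine to give the macrocyclic diol N,O-acetal F4, so that the attacked face carries only a small free hydroxyl. The Mannich reaction is then run with BF3·OEt2 and excess 42 to give the diol butenolide adduct F5. Hydrogenation of F5 over Rh/Al2O3 gives 46, where the route is rejoined.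

## Further compounds

F1 | step 13 | dimethyl acetal of aldehyde acid 26 | CC[C@@H]([C@@H]1OC(=O)[C@@](O[Si](C)(C)C(C)(C)C)(CC(OC)OC)[C@H]1CC(=O)O)CO[Si](c2ccccc2)(c2ccccc2)C(C)(C)C
F2 | step 13 | N-allyl amide lactone dimethyl acetal | CC[C@@H]([C@@H]1OC(=O)C[C@@H]1[C@](O[Si](C)(C)C(C)(C)C)(CC(OC)OC)C(=O)NCC=C)CO[Si](c2ccccc2)(c2ccccc2)C(C)(C)C
F3 | step 19 | open-chain butenolide Mannich adduct of 39 | CC[C@@H]([C@@H]1OC(=O)[C@@H](C)[C@@H]1[C@]2(O[Si](C)(C)C(C)(C)C)C[C@@H]([C@@H]3C=C(C)C(=O)O3)N(CC=C)C2=O)C(O[Si](C)(C)C(C)(C)C)CC=C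
F4 | step 21 | macrocyclic diol N,O-acetal | CC[C@@H]1C(O)CC=CCN2C(=O)[C@@](O)(CC2OC)[C@@H]2[C@H]1OC(=O)[C@H]2C
F5 | step 21 | macrocyclic diol butenolide adduct | CC[C@@H]1C(O)CC=CCN2C(=O)[C@@](O)(C[C@H]2[C@@H]2C=C(C)C(=O)O2)[C@@H]2[C@H]1OC(=O)[C@H]2C
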